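**Retrosynthetic overview**

1. Ring letters: A = trioxygenated benzene, B = dihydropyran on A, C = 4-pyranone, D = furan, E = second benzene, F = 2H-pyran on E. Ring C is opened at its O–C bond to the furan carbon (addition–elimination, MeSH lost). Ring D is cut by a formal (3+2) annulation of an aroyl ketene dithioacetal (rings A/B) with 2,2-dimethyl-2H-chromene-5,8-dione (rings E/F).
2. The A/B ketone comes from a 5,7-dioxygenated 2,2-dimethylchroman by two successive directed ortho-lithiations: prenyl between the two MOM ethers, then acetyl at the last aromatic C–H.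
3. Ring B is cut at its aryl C–O and aryl C–CH2 bonds. 3,5-Bis(benzyloxy)benzyne and 3-methylbut-2-enal combine in a (2+2)/4π-opening/oxa-6π cascade to the 2H-chromene, which is saturated (with debenzylation) in the next step.
4. Enabling feature: in ring A the carbon bearing the ring B oxygen and the carbon bearing the ring B CH2 are ortho neighbours, the latter is flanked by an oxygen-bearing carbon (1,3,5-oxygenation), and the quaternary C(CH3)2 of ring B sits on the ring oxygen. An alkoxy-polarised aryne and a β,β-dimethyl enal map exactly onto this.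
5. Ring order: A and E bought; B (step 4); F (step 11); D (step 13); C (step 15).

Key step: step 4

Remark: the target has no stereocentre, so no stereocontrol is needed; transient chiral intermediates are racemic.

**Route**

Step 1
Reactants: 1 3,5-bis(benzyloxy)phenol
Product: 2 3,5-bis(benzyloxy)phenyl N-isopropylcarbamate
Conditions: i-PrNCO, Et3N (cat.), CH2Cl2, rt
Reagents that add atoms: isopropyl isocyanate CC(C)N=C=O
Why: Base-catalysed addition of the phenol to the isocyanate (carbamoylation) installs a strong ortho-directing group that can be removed again under mild conditions.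

Step 2
Reactants: 2 3,5-bis(benzyloxy)phenyl N-isopropylcarbamate
Product: 6 3,5-bis(benzyloxy)-2-(trimethylsilyl)phenyl N-isopropylcarbamate, via N-silyl carbamate 3 (not isolated), via aryllithium 4 (not isolated), via bis-silyl carbamate 5 (not isolated)
Conditions: TBSOTf, TMEDA, Et2O, 0 °C to rt; n-BuLi, TMEDA, −78 °C; TMSCl, −78 °C to rt; aq. NaHSO4
Reagents that add atoms: chlorotrimethylsilane C[Si](C)(C)Cl
Why: Directed ortho-metalation: after N-silylation in the flask the O-aryl carbamate directs lithiation to C2 (C2 and C6 are equivalent by symmetry, each flanked by a benzyloxy group), the aryllithium is C-silylated and the N-silyl group falls off on acidic work-up.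

Step 3
Reactants: 6 3,5-bis(benzyloxy)-2-(trimethylsilyl)phenyl N-isopropylcarbamate
Product: 8 3,5-bis(benzyloxy)-2-(trimethylsilyl)phenyl trifluoromethanesulfonate, via silylphenol 7 (not isolated)
Conditions: Et2NH, DBU, MeCN, 40 °C; then PhNTf2, rt
Reagents that add atoms: N-phenylbis(trifluoromethanesulfonimide) O=S(=O)(N(c1ccccc1)S(=O)(=O)C(F)(F)F)C(F)(F)F
Why: Amine-mediated carbamate cleavage (E1cB loss of isopropyl isocyanate, trapped by Et2NH) frees the phenoxide, which is O-triflated in the same flask without touching the aryl–silicon bond.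

Step 4
Reactants: 8 3,5-bis(benzyloxy)-2-(trimethylsilyl)phenyl trifluoromethanesulfonate; 9 3-methylbut-2-enal
Product: 13 5,7-bis(benzyloxy)-2,2-dimethyl-2H-chromene, via aryne 10 (not isolated), via benzoxete 11 (not isolated), via ortho-quinone methide 12 (not isolated)
Conditions: CsF, 9 (excess), MeCN, rt to 45 °C
Reagents that add atoms: none
Why: Fluoride removes the silyl group and triflate leaves to give the 3,5-dialkoxyaryne 10; the carbonyl oxygen of 9 adds to the aryne carbon remote from the neighbouring benzyloxy group and the aryl anion formed next to that group closes on the oxocarbenium carbon, a stepwise polar (2+2) addition that makes the aryl C–O and the aryl C–C bond and the four-membered benzoxete 11. Thermal 4π ring opening of 11 gives the ortho-quinone methide 12, whose oxatriene closes by a thermal oxa-6π electrocyclisation (oxygen onto the dimethyl-substituted terminus) to the six-membered 2H-pyran of 13. The closest known reaction type is the aryne/α,β-unsaturated aldehyde cascade to 2H-chromenes. No stereocentre is formed. The step needs one regioisomer: the inductively withdrawing C3 benzyloxy group polarises the aryne so that oxygen goes to C1 and carbon to C2, which should give the 5,7- and not the 6,8-dioxygenated chromene. The excess of enal and the fast intramolecular electrocyclisation should keep 12 from adding a second aryne.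

Step 5
Reactants: 13 5,7-bis(benzyloxy)-2,2-dimethyl-2H-chromene
Product: 14 2,2-dimethylchroman-5,7-diol
Conditions: H2 (1 atm), Pd/C, EtOAc–MeOH, rt
Reagents that add atoms: none
Why: Heterogeneous catalytic hydrogenation saturates the styrenic C3=C4 bond and hydrogenolyses both benzyl ethers in one operation, at a stage where no other reducible group is present.

Step 6
Reactants: 14 2,2-dimethylchroman-5,7-diol
Product: 15 5,7-bis(methoxymethoxy)-2,2-dimethylchroman
Conditions: MOMCl, i-Pr2NEt, CH2Cl2, 0 °C to rt
Reagents that add atoms: chloromethyl methyl ether COCCl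
Why: O-alkylation of both phenols (Williamson-type acetal formation) installs groups that direct ortho-lithiation and come off at the end under mild acid.

Step 7
Reactants: 15 5,7-bis(methoxymethoxy)-2,2-dimethylchroman; 16 1-bromo-3-methylbut-2-ene
Product: 18 5,7-bis(methoxymethoxy)-2,2-dimethyl-6-(3-methylbut-2-en-1-yl)chroman, via aryllithium 17 (not isolated)
Conditions: n-BuLi, THF, 0 °C; CuBr·SMe2 (10 mol %), 16, −78 °C to rt
Reagents that add atoms: none
Why: Directed ortho-metalation should occur at C6, the only position flanked by two chelating MOM ethers, and copper-catalysed allylic substitution of the aryllithium at the primary carbon of prenyl bromide gives the linear prenyl group.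

Step 8
Reactants: 18 5,7-bis(methoxymethoxy)-2,2-dimethyl-6-(3-methylbut-2-en-1-yl)chroman; 19 N-methoxy-N-methylacetamide
Product: 21 1-[5,7-bis(methoxymethoxy)-2,2-dimethyl-6-(3-methylbut-2-en-1-yl)chroman-8-yl]ethan-1-one, via aryllithium 20 (not isolated)
Conditions: n-BuLi, TMEDA, THF, −20 to 0 °C; 19, −78 °C to rt; H2O
Reagents that add atoms: none
Why: A second directed ortho-metalation at the last aromatic C–H (C8, between the C7 MOM ether and the ring oxygen) is followed by acylation with the N-methoxy-N-methylamide, whose chelated tetrahedral adduct prevents over-addition.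

Step 9
Reactants: 21 1-[5,7-bis(methoxymethoxy)-2,2-dimethyl-6-(3-methylbut-2-en-1-yl)chroman-8-yl]ethan-1-one; 22 carbon disulfide
Product: 24 1-[5,7-bis(methoxymethoxy)-2,2-dimethyl-6-(3-methylbut-2-en-1-yl)chroman-8-yl]-3,3-bis(methylsulfanyl)prop-2-en-1-one, via disodium dithiolate 23 (not isolated)
Conditions: NaH, 22, THF–DMF, 0 °C; MeI, 0 °C to rt
Reagents that add atoms: iodomethane CI
Why: Standard α-oxo ketene dithioacetal synthesis: the methyl ketone enolate adds to CS2 and the dithiolate is S-methylated twice, while the ortho MOM ether keeps the acetal from closing to a chromone at this stage.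

Step 10
Reactants: 25 2,5-dimethoxyphenol; 26 3-chloro-3-methylbut-1-yne
Product: 27 1,4-dimethoxy-2-[(2-methylbut-3-yn-2-yl)oxy]benzene
Conditions: DBU, CuCl2 (cat.), MeCN, 0 °C to rt
Reagents that add atoms: none
Why: Copper-catalysed O-propargylation of a phenol with a tertiary propargylic chloride gives the aryl 1,1-dimethylpropargyl ether.

Step 11
Reactants: 27 1,4-dimethoxy-2-[(2-methylbut-3-yn-2-yl)oxy]benzene
Product: 30 5,8-dimethoxy-2,2-dimethyl-2H-chromene, via allenylphenol 28 (not isolated), via ortho-quinone methide 29 (not isolated)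
Conditions: PhNEt2, 190 °C
Reagents that add atoms: none
Why: Aromatic propargyl Claisen rearrangement to the only free ortho carbon, tautomerisation, 1,5-hydrogen shift and oxa-6π electrocyclisation form ring F with its oxygen on the carbon next to a methoxy group.

Step 12
Reactants: 30 5,8-dimethoxy-2,2-dimethyl-2H-chromene
Product: 31 2,2-dimethyl-2H-chromene-5,8-dione
Conditions: (NH4)2Ce(NO3)6, MeCN–H2O, 0 °C
Reagents that add atoms: water O
Why: Oxidative demethylation of a para-dimethoxyarene by a one-electron oxidant gives the para-quinone, with water supplying the carbonyl oxygens.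

Step 13
Reactants: 24 1-[5,7-bis(methoxymethoxy)-2,2-dimethyl-6-(3-methylbut-2-en-1-yl)chroman-8-yl]-3,3-bis(methylsulfanyl)prop-2-en-1-one; 31 2,2-dimethyl-2H-chromene-5,8-dione
Product: 33 [5,7-bis(methoxymethoxy)-2,2-dimethyl-6-(3-methylbut-2-en-1-yl)chroman-8-yl] ketone of a 5-hydroxy-2-(methylsulfanyl)benzofuran-3-yl unit that carries a 2,2-dimethyl-2H-pyran fused at benzofuran C6–C7 (oxygen on C6), via hydroquinone adduct 32 (not isolated)
Conditions: CuBr2 (5 mol %), BF3·OEt2 (10 mol %), MeCN, rt
Reagents that add atoms: none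
Why: Lewis-acid-catalysed formal (3+2) annulation of an α-oxo ketene dithioacetal with a para-quinone (Nenitzescu-type benzofuran synthesis): the α-carbon adds in Michael fashion at quinone C6 (β to the C8 carbonyl, the C5 carbonyl being deactivated as a vinylogous ester of the ring oxygen), and after aromatisation the hydroxyl ortho to the new C–C bond closes on the dithio-stabilised cation and expels methanethiol.

Step 14
Reactants: 33 the bis-MOM benzofuranyl ketone of step 13
Product: 34 [5,7-dihydroxy-2,2-dimethyl-6-(3-methylbut-2-en-1-yl)chroman-8-yl] ketone of the same 5-hydroxy-2-(methylsulfanyl)pyranobenzofuran-3-yl unit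
Conditions: HCl (1 M), MeOH, 40 °C
Reagents that add atoms: none
Why: Acid-catalysed acetal exchange with methanol removes both MOM groups under conditions commonly used for MOM removal next to prenyl and 2,2-dimethylchromene units.

Step 15
Reactants: 34 the trihydroxy benzofuranyl ketone of step 14
Product: 35 CNP0081330.0 (target)
Conditions: K2CO3, DMF, 70 °C, argon; aq. NH4Cl
Reagents that add atoms: none
Why: Intramolecular addition–elimination (oxa-Michael addition of the phenoxide ortho to the ketone at the sulfur-bearing furan carbon, then loss of methanethiolate) closes the 4-pyranone ring C as in the synthesis of 2-substituted chromones from ortho-hydroxyaryl ketene dithioacetals; the second ring A phenol is para to the ketone and cannot cyclise.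

**Compound list**

1 | 3,5-bis(benzyloxy)phenol | Oc1cc(OCc2ccccc2)cc(OCc2ccccc2)c1 | starting material
2 | 3,5-bis(benzyloxy)phenyl N-isopropylcarbamate | CC(C)NC(=O)Oc1cc(OCc2ccccc2)cc(OCc2ccccc2)c1 | intermediate
3 | N-(tert-butyldimethylsilyl) derivative of 2 (not isolated) | CC(C)N(C(=O)Oc1cc(OCc2ccccc2)cc(OCc2ccccc2)c1)[Si](C)(C)C(C)(C)C | intermediate
4 | 2-lithio derivative of 3 (not isolated) | CC(C)N(C(=O)Oc1cc(OCc2ccccc2)cc(OCc2ccccc2)c1[Li])[Si](C)(C)C(C)(C)C | intermediate
5 | 2-(trimethylsilyl) derivative of 3 (not isolated) | CC(C)N(C(=O)Oc1cc(OCc2ccccc2)cc(OCc2ccccc2)c1[Si](C)(C)C)[Si](C)(C)C(C)(C)C | intermediate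
6 | 3,5-bis(benzyloxy)-2-(trimethylsilyl)phenyl N-isopropylcarbamate | CC(C)NC(=O)Oc1cc(OCc2ccccc2)cc(OCc2ccccc2)c1[Si](C)(C)C | intermediate
7 | 3,5-bis(benzyloxy)-2-(trimethylsilyl)phenol (not isolated) | Oc1cc(OCc2ccccc2)cc(OCc2ccccc2)c1[Si](C)(C)C | intermediate
8 | 3,5-bis(benzyloxy)-2-(trimethylsilyl)phenyl trifluoromethanesulfonate | O=S(=O)(Oc1cc(OCc2ccccc2)cc(OCc2ccccc2)c1[Si](C)(C)C)C(F)(F)F | intermediate
9 | 3-methylbut-2-enal | CC(C)=CC=O | starting material
10 | 3,5-bis(benzyloxy)benzyne (not isolated) | C1#CC(OCc2ccccc2)=CC(OCc2ccccc2)=C1 | intermediate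
11 | 3,5-bis(benzyloxy)-2-(2-methylprop-1-enyl)-2H-benzo[b]oxete, racemic (not isolated) | CC(C)=CC1Oc2cc(OCc3ccccc3)cc(OCc3ccccc3)c12 | intermediate
12 | (Z)-3,5-bis(benzyloxy)-6-(3-methylbut-2-enylidene)cyclohexa-2,4-dien-1-one, ortho-quinone methide (not isolated) | CC(C)=C/C=C1\C(=O)C=C(OCc2ccccc2)C=C1OCc1ccccc1 | intermediate
13 | 5,7-bis(benzyloxy)-2,2-dimethyl-2H-chromene | CC1(C)C=Cc2c(OCc3ccccc3)cc(OCc3ccccc3)cc2O1 | intermediate
14 | 2,2-dimethylchroman-5,7-diol | CC1(C)CCc2c(O)cc(O)cc2O1 | intermediate
15 | 5,7-bis(methoxymethoxy)-2,2-dimethylchroman | COCOc1cc(OCOC)c2CCC(C)(C)Oc2c1 | intermediate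
16 | 1-bromo-3-methylbut-2-ene | CC(C)=CCBr | starting material
17 | 6-lithio-5,7-bis(methoxymethoxy)-2,2-dimethylchroman (not isolated) | COCOc1cc2OC(C)(C)CCc2c(OCOC)c1[Li] | intermediate
18 | 5,7-bis(methoxymethoxy)-2,2-dimethyl-6-(3-methylbut-2-en-1-yl)chroman | CC(C)=CCc1c(OCOC)cc2OC(C)(C)CCc2c1OCOC | intermediate
19 | N-methoxy-N-methylacetamide | CON(C)C(C)=O | starting material
20 | 8-lithio derivative of 18 (not isolated) | CC(C)=CCc1c(OCOC)c([Li])c2OC(C)(C)CCc2c1OCOC | intermediate
21 | 1-[5,7-bis(methoxymethoxy)-2,2-dimethyl-6-(3-methylbut-2-en-1-yl)chroman-8-yl]ethan-1-one | CC(C)=CCc1c(OCOC)c(C(C)=O)c2OC(C)(C)CCc2c1OCOC | intermediate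
22 | carbon disulfide | S=C=S | starting material
23 | disodium 3-aryl-3-oxoprop-1-ene-1,1-bis(thiolate), aryl as in 21 (not isolated) | [Na+].[Na+].[S-]C([S-])=CC(=O)c1c(OCOC)c(CC=C(C)C)c(OCOC)c2CCC(C)(C)Oc12 | intermediate
24 | 1-[5,7-bis(methoxymethoxy)-2,2-dimethyl-6-(3-methylbut-2-en-1-yl)chroman-8-yl]-3,3-bis(methylsulfanyl)prop-2-en-1-one | CSC(SC)=CC(=O)c1c(OCOC)c(CC=C(C)C)c(OCOC)c2CCC(C)(C)Oc12 | intermediate
25 | 2,5-dimethoxyphenol | COc1ccc(OC)c(O)c1 | starting material
26 | 3-chloro-3-methylbut-1-yne | CC(C)(Cl)C#C | starting material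
27 | 1,4-dimethoxy-2-[(2-methylbut-3-yn-2-yl)oxy]benzene | COc1ccc(OC)c(OC(C)(C)C#C)c1 | intermediate
28 | 3,6-dimethoxy-2-(3-methylbuta-1,2-dienyl)phenol (not isolated) | COc1ccc(OC)c(C=C=C(C)C)c1O | intermediate
29 | (Z)-2,5-dimethoxy-6-(3-methylbut-2-enylidene)cyclohexa-2,4-dien-1-one, ortho-quinone methide (not isolated) | COC1=CC=C(OC)/C(=C/C=C(C)C)C1=O | intermediate
30 | 5,8-dimethoxy-2,2-dimethyl-2H-chromene | COc1ccc(OC)c2c1OC(C)(C)C=C2 | intermediate
31 | 2,2-dimethyl-2H-chromene-5,8-dione | O=C1C=CC(=O)C2=C1OC(C)(C)C=C2 | intermediate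
32 | 1-aryl-2-(5,8-dihydroxy-2,2-dimethyl-2H-chromen-6-yl)-3,3-bis(methylsulfanyl)prop-2-en-1-one, aryl as in 21 (not isolated) | CSC(SC)=C(C(=O)c1c(OCOC)c(CC=C(C)C)c(OCOC)c2CCC(C)(C)Oc12)c1cc(O)c2OC(C)(C)C=Cc2c1O | intermediate
33 | bis-MOM aryl ketone of the 5-hydroxy-2-(methylsulfanyl)benzofuran-3-yl unit with 2,2-dimethyl-2H-pyran fused at C6–C7 (O on C6) | CSc1oc2c3C=CC(C)(C)Oc3c(O)cc2c1C(=O)c1c(OCOC)c(CC=C(C)C)c(OCOC)c2CCC(C)(C)Oc12 | intermediate
34 | trihydroxy ketone, 33 without both MOM groups | CSc1oc2c3C=CC(C)(C)Oc3c(O)cc2c1C(=O)c1c(O)c(CC=C(C)C)c(O)c2CCC(C)(C)Oc12 | intermediate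
35 | CNP0081330.0 | CC(C)=CCc1c(O)c2c(c3c(=O)c4c(oc13)oc1c3c(c(O)cc14)OC(C)(C)C=C3)OC(C)(C)CC2 | target

**Step count and risks**

Total steps: 15. Longest linear sequence: 12 (steps 1–9, 13, 14, 15); the quinone branch (steps 10–12) joins at step 13.

Steps most likely to fail:

1. Step 13. What may go wrong: sluggish conjugate addition by the hindered, weakly nucleophilic α-carbon, Lewis-acid-induced loss of a MOM group followed by premature chromone closure or hydroalkoxylation of the prenyl group, and erosion of the regioselectivity of the attack on the unsymmetrical quinone. The fallback sets out from 21 and returns at 35; it replaces the Lewis acid by a Brønsted acid and the dithioacetal by a more nucleophilic enamine. Condensation of 21 with Me2NCH(OMe)2 (toluene, 100 °C) should give the (E)-enaminone F1. The Nenitzescu benzofuran synthesis of F1 with quinone 31 in acetic acid at rt should give, with loss of dimethylamine, the 3-aroyl-5-hydroxybenzofuran F2 (hydrogen in place of methylsulfanyl). Carbonyl-assisted methanolysis (dilute HCl, MeOH, 0 °C) should remove only the MOM group ortho to the ketone to give the mono-MOM hydroxy ketone F3. Base-mediated oxa-Michael addition of that phenol to the furan carbon next to oxygen and dehydrogenation (K2CO3, then DDQ, dioxane, rt), the counterpart of the cyclodehydrogenation of 2'-hydroxyisoflavones, should close ring C to the MOM-protected coumaronochromone F4. HCl in MeOH at 40 °C then gives 35.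

2. Step 4. What may go wrong: slow addition of the weakly nucleophilic enal oxygen to the aryne, a competing ene reaction of the aryne with the allylic methyl C–H bonds, and fluoride-induced self-condensation of the enal. The fallback sets out from 8 and returns at 13; it keeps the aryne as the source of the aryl C–O and aryl C–C bonds but uses a better oxygen nucleophile. Generation of the aryne from 8 with CsF in DMF (insertion into the formamide C=O bond, then aqueous work-up) should give 2,4-bis(benzyloxy)-6-hydroxybenzaldehyde F5 with the same regiochemistry. Addition of 2-methylprop-1-enylmagnesium bromide (excess, THF, 0 °C) should give the racemic allylic alcohol F6. Mild acid (PPTS, toluene, 80 °C) dehydrates F6 to the ortho-quinone methide 12, which closes by oxa-6π electrocyclisation to 13.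

3. Step 8. What may go wrong: competing deprotonation at the benzylic and allylic CH2 of the prenyl group instead of the ring, and enolisation of the acylating agent by the aryllithium. The fallback sets out from 18 and returns at 21; it replaces deprotonation by electrophilic substitution and halogen–lithium exchange. Bromination of 18 at its only free aromatic position (NBS, MeCN, −30 °C) should give the 8-bromochroman F7. Bromine–lithium exchange (t-BuLi, THF, −78 °C) and addition to acetaldehyde should give the racemic carbinol F8. Oxidation of the benzylic alcohol (MnO2, CH2Cl2, rt) gives 21.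

Further compounds
F1 | step 13 | (E)-3-(dimethylamino)-1-[5,7-bis(methoxymethoxy)-2,2-dimethyl-6-(3-methylbut-2-en-1-yl)chroman-8-yl]prop-2-en-1-one | CN(C)/C=C/C(=O)c1c(OCOC)c(CC=C(C)C)c(OCOC)c2CCC(C)(C)Oc12
F2 | step 13 | bis-MOM aryl ketone of the 5-hydroxybenzofuran-3-yl unit with 2,2-dimethyl-2H-pyran fused at C6–C7 (33 with H in place of SCH3) | O=C(c1coc2c3C=CC(C)(C)Oc3c(O)cc12)c1c(OCOC)c(CC=C(C)C)c(OCOC)c2CCC(C)(C)Oc12
F3 | step 13 | F2 without the MOM group ortho to the ketone | O=C(c1coc2c3C=CC(C)(C)Oc3c(O)cc12)c1c(O)c(CC=C(C)C)c(OCOC)c2CCC(C)(C)Oc12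
F4 | step 13 | mono-MOM ether of 35 at the ring A hydroxyl | O=c1c2c3cc(O)c4OC(C)(C)C=Cc4c3oc2oc2c(CC=C(C)C)c(OCOC)c3CCC(C)(C)Oc3c12
F5 | step 4 | 2,4-bis(benzyloxy)-6-hydroxybenzaldehyde | O=Cc1c(O)cc(OCc2ccccc2)cc1OCc1ccccc1
F6 | step 4 | 3,5-bis(benzyloxy)-2-(1-hydroxy-3-methylbut-2-en-1-yl)phenol, racemic | CC(C)=CC(O)c1c(O)cc(OCc2ccccc2)cc1OCc1ccccc1
F7 | step 8 | 8-bromo-5,7-bis(methoxymethoxy)-2,2-dimethyl-6-(3-methylbut-2-en-1-yl)chroman | CC(C)=CCc1c(OCOC)c(Br)c2OC(C)(C)CCc2c1OCOC
F8 | step 8 | 1-[5,7-bis(methoxymethoxy)-2,2-dimethyl-6-(3-methylbut-2-en-1-yl)chroman-8-yl]ethan-1-ol, racemic | CC(C)=CCc1c(OCOC)c(C(C)O)c2OC(C)(C)CCc2c1OCOC
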